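**Plan**

1. Locants are those of the target name: C1 bridgehead CH, C2 C=O, C3 C–OMe, C4 =CH, C5 allyl-bearing quaternary C, C6 CH–CH3, C7 CH–aryl, C8 bridge C=O. The retrosynthesis first removes the C3 enol ether methyl and lowers C3 and C8 to CH2 and CH–OAc, then cuts C1–C8 and C5–C6 of the cyclopentanone ring C1–C8–C5–C6–C7 together.
2. Feature used: C1 is alpha to the C2 carbonyl and carries C7, whose other neighbour C6 bears a methyl and is bonded to C5. An alpha-keto radical at C1 bearing a 1-arylallyl group can therefore close onto C8 of a C5=C8 enol acetate, and the C5 radical can close onto the vinyl group, whose CH2 end becomes the C6 methyl.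
3. Forward: iridium-catalysed allylation of tert-butyl acetoacetate sets C7. Gamma-alkylation of its dianion with a bromo enol acetate made from pent-4-enal joins the chain. Bromination and loss of the ester group give the alpha-bromo ketone.
4. The radical tandem closes the six-membered ring (C1–C8) and the five-membered ring (C5–C6) in one step, and the seven-membered ring comes with them. C3 is then hydroxylated, both carbinols are oxidised and the diosphenol is O-methylated.
5. Stereochemistry: C7 comes from catalysis. C1, C5 and C6 are relayed from C7 in the radical step (allylic strain at the radical, bridge geometry, chair-like 5-exo transition state).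

Key step: step 8

Assumption: stereo elements that are destroyed later (enol acetate geometry, the acidic carbon of the beta-keto esters, the bromine-bearing carbon, the acetoxy- and hydroxy-bearing carbons) are carried as mixtures and left undefined in names and SMILES; pent-4-enal, tert-butyl acetoacetate and (E)-3,4-dimethoxycinnamyl alcohol are taken as commercial.

**Route**

Step 1
Reactants: 1 pent-4-enal
Product: 2 2-methylidenepent-4-enal
Conditions: aq. CH2O (37%), pyrrolidine (0.1 equiv), propanoic acid (0.1 equiv), i-PrOH, 45 °C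
Reagents that add atoms: formaldehyde (C=O)
Why: Amine-catalysed Mannich condensation of an enolisable aldehyde with formaldehyde followed by elimination (alpha-methylenation) should give the 2-substituted acrolein.

Step 2
Reactants: 2 2-methylidenepent-4-enal
Product: 3 2-(bromomethyl)penta-1,4-dien-1-yl acetate
Conditions: AcBr (1.05 equiv), ZnCl2 (0.02 equiv), CH2Cl2, −20 °C to 0 °C
Reagents that add atoms: acetyl bromide (CC(=O)Br)
Why: ZnCl2-catalysed 1,4-addition of an acyl bromide to an enal (bromide to the beta carbon, acyl to oxygen), known for acrolein and methacrolein, should give the gamma-bromo enol acetate and so fix the future C8 at the enol ester level.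

Step 3
Reactants: 4 (2E)-3-(3,4-dimethoxyphenyl)prop-2-en-1-ol
Product: 5 (2E)-3-(3,4-dimethoxyphenyl)prop-2-en-1-yl methyl carbonate
Conditions: ClCO2Me (1.2 equiv), pyridine (1.5 equiv), CH2Cl2, 0 °C
Reagents that add atoms: methyl chloroformate (COC(=O)Cl)
Why: Acylation of the primary allylic alcohol should give the methyl carbonate, the standard leaving group for iridium-catalysed allylic substitution.

Step 4
Reactants: 6 tert-butyl 3-oxobutanoate; 5 (2E)-3-(3,4-dimethoxyphenyl)prop-2-en-1-yl methyl carbonate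
Product: 7 tert-butyl 2-[(1R)-1-(3,4-dimethoxyphenyl)prop-2-en-1-yl]-3-oxobutanoate
Conditions: [Ir(cod)Cl]2 (0.02 equiv), BINOL-derived phosphoramidite with a bis(1-phenylethyl)amine unit (0.04 equiv; the enantiomer that gives the R centre), TBD (0.08 equiv), 6 (2 equiv), THF, rt
Reagents that add atoms: none
Why: Iridium-catalysed branched-selective asymmetric allylic alkylation of a beta-keto ester with a cinnamyl carbonate should give the 1-arylallyl product, with the catalyst setting the benzylic centre (the later C7).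

Step 5
Reactants: 7 tert-butyl 2-[(1R)-1-(3,4-dimethoxyphenyl)prop-2-en-1-yl]-3-oxobutanoate; 3 2-(bromomethyl)penta-1,4-dien-1-yl acetate
Product: 8 tert-butyl 7-(acetyloxy)-2-[(1R)-1-(3,4-dimethoxyphenyl)prop-2-en-1-yl]-3-oxo-6-(prop-2-en-1-yl)hept-6-enoate
Conditions: NaH (1.1 equiv), THF, 0 °C; n-BuLi (1.05 equiv), 0 °C; 3, −78 °C to −30 °C; aq. NH4Cl
Reagents that add atoms: none
Why: The dianion of a beta-keto ester is alkylated at its terminal (gamma) carbon, and SN2 attack on the allylic bromide should be much faster at −78 °C than acyl transfer from the enol acetate.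

Step 6
Reactants: 8 tert-butyl 7-(acetyloxy)-2-[(1R)-1-(3,4-dimethoxyphenyl)prop-2-en-1-yl]-3-oxo-6-(prop-2-en-1-yl)hept-6-enoate
Product: 9 tert-butyl 7-(acetyloxy)-2-bromo-2-[(1S)-1-(3,4-dimethoxyphenyl)prop-2-en-1-yl]-3-oxo-6-(prop-2-en-1-yl)hept-6-enoate
Conditions: NBS (1.05 equiv), Mg(ClO4)2 (0.1 equiv), EtOAc, 0 °C
Reagents that add atoms: N-bromosuccinimide (O=C1CCC(=O)N1Br)
Why: Lewis acid-catalysed electrophilic bromination of the enol of a 2-substituted beta-keto ester should place bromine on the only doubly activated carbon, which fixes the later radical site (the descriptor changes only because of ligand priority).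

Step 7
Reactants: 9 tert-butyl 7-(acetyloxy)-2-bromo-2-[(1S)-1-(3,4-dimethoxyphenyl)prop-2-en-1-yl]-3-oxo-6-(prop-2-en-1-yl)hept-6-enoate
Product: 11 (7S)-6-bromo-7-(3,4-dimethoxyphenyl)-5-oxo-2-(prop-2-en-1-yl)nona-1,8-dien-1-yl acetate, via bromo keto acid 10 (not isolated)
Conditions: TFA, CH2Cl2 (1:4), 0 °C to rt
Reagents that add atoms: none
Why: Acidolysis of the tert-butyl ester gives the alpha-bromo beta-keto acid, which should lose CO2 at room temperature and leave the alpha-bromo ketone with bromine only on the carbon next to the stereocentre.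

Step 8
Reactants: 11 (7S)-6-bromo-7-(3,4-dimethoxyphenyl)-5-oxo-2-(prop-2-en-1-yl)nona-1,8-dien-1-yl acetate
Product: 12 (1S,5S,6R,7R)-6-(3,4-dimethoxyphenyl)-7-methyl-4-oxo-1-(prop-2-en-1-yl)bicyclo[3.2.1]octan-8-yl acetate
Conditions: (Me3Si)3SiH (1.3 equiv), AIBN (0.2 equiv), toluene (0.01 M), 85 °C, silane and initiator added over 8 h
Reagents that add atoms: none
Why: Bromine abstraction by the silyl radical gives the alpha-keto radical at C1 (target numbering), which adds to C8, the acetoxy-bearing end of the C5=C8 enol acetate; the tertiary C5 radical then adds to the internal carbon of the vinyl group on C7, and the primary radical takes hydrogen from the silane so that its CH2 becomes the C6 methyl. The closest known reaction type is the tandem radical cyclisation of an alpha-carbonyl radical that carries an allyl group and a 4-alkenyl chain (6-endo then 5-exo) to a bicyclo[3.2.1]octane, here started from an alpha-bromo ketone under silane chain conditions. The six-membered ring C1–C2–C3–C4–C5–C8 closes 6-endo-trig and the five-membered ring C1–C8–C5–C6–C7 closes 5-exo-trig, and the seven-membered ring results from the two. C1 is set by allylic strain at the radical (C7–H lies in the plane of the enoxyl system and C8 approaches anti to the aryl group, which places aryl exo), C5 follows from the geometry of the bridge, C6 is set in a chair-like 5-exo transition state with the vinyl CH2 eclipsing C7–H so that methyl ends trans to aryl (endo), and the C8 configuration is without consequence because C8 becomes a ketone. The step needs 6-endo over 5-exo in the first closure, which the ring carbonyl of the alpha-keto radical and the fully substituted C5 should secure, and cyclisation faster than hydrogen transfer, which slow addition of the silane should secure. The final primary radical should not add to the allyl group on C5, because that closure would need a five-membered ring fused across a bond whose dihedral angle is near 80 degrees.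

Step 9
Reactants: 12 (1S,5S,6R,7R)-6-(3,4-dimethoxyphenyl)-7-methyl-4-oxo-1-(prop-2-en-1-yl)bicyclo[3.2.1]octan-8-yl acetate
Product: 14 (1R,5S,6R,7R)-6-(3,4-dimethoxyphenyl)-3-hydroxy-7-methyl-4-oxo-1-(prop-2-en-1-yl)bicyclo[3.2.1]octan-8-yl acetate, via silyl enol ether 13 (not isolated)
Conditions: TMSOTf (1.2 equiv), Et3N (1.5 equiv), CH2Cl2, 0 °C; then dimethyldioxirane (1.05 equiv), acetone, −40 °C; then citric acid, MeOH, rt
Reagents that add atoms: dimethyldioxirane (CC1(C)OO1)
Why: Rubottom oxidation: the ketone can enolise only toward its CH2 neighbour (the other alpha carbon is a bridgehead), and the electron-rich silyl enol ether should be epoxidised far faster than the allyl group (the C1 descriptor changes only because of ligand priority).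

Step 10
Reactants: 14 (1R,5S,6R,7R)-6-(3,4-dimethoxyphenyl)-3-hydroxy-7-methyl-4-oxo-1-(prop-2-en-1-yl)bicyclo[3.2.1]octan-8-yl acetate
Product: 15 (1S,5R,6R,7R)-7-(3,4-dimethoxyphenyl)-3,8-dihydroxy-6-methyl-5-(prop-2-en-1-yl)bicyclo[3.2.1]octan-2-one
Conditions: K2CO3 (0.2 equiv), MeOH, 0 °C
Reagents that add atoms: none
Why: Base-catalysed transesterification with methanol should remove the acetyl group and free the bridge carbinol.

Step 11
Reactants: 15 (1S,5R,6R,7R)-7-(3,4-dimethoxyphenyl)-3,8-dihydroxy-6-methyl-5-(prop-2-en-1-yl)bicyclo[3.2.1]octan-2-one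
Product: 16 (1S,5S,6R,7R)-7-(3,4-dimethoxyphenyl)-3-hydroxy-6-methyl-5-(prop-2-en-1-yl)bicyclo[3.2.1]oct-3-ene-2,8-dione
Conditions: Dess–Martin periodinane (3 equiv), NaHCO3, CH2Cl2, rt
Reagents that add atoms: none
Why: Dess–Martin oxidation should convert both secondary carbinols into ketones, and the resulting 1,2-dione can enolise only toward C4 (C1 is a bridgehead), so it should rest as the diosphenol.

Step 12
Reactants: 16 (1S,5S,6R,7R)-7-(3,4-dimethoxyphenyl)-3-hydroxy-6-methyl-5-(prop-2-en-1-yl)bicyclo[3.2.1]oct-3-ene-2,8-dione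
Product: 17 (1S,5S,6R,7R)-7-(3,4-dimethoxyphenyl)-3-methoxy-6-methyl-5-(prop-2-en-1-yl)bicyclo[3.2.1]oct-3-ene-2,8-dione (kadsurenin D)
Conditions: Me2SO4 (1.2 equiv), K2CO3 (1.5 equiv), acetone, rt
Reagents that add atoms: dimethyl sulfate (COS(=O)(=O)OC)
Why: O-Alkylation of the acidic diosphenol with a hard methylating agent under non-nucleophilic base should give the 2-methoxy enone without opening the non-enolisable 1,3-diketone.

**Compound list**

1 | pent-4-enal | C=CCCC=O | starting material
2 | 2-methylidenepent-4-enal | C=CCC(=C)C=O | intermediate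
3 | 2-(bromomethyl)penta-1,4-dien-1-yl acetate (E/Z mixture) | CC(=O)OC=C(CBr)CC=C | intermediate
4 | (2E)-3-(3,4-dimethoxyphenyl)prop-2-en-1-ol | OC/C=C/c1ccc(OC)c(OC)c1 | starting material
5 | (2E)-3-(3,4-dimethoxyphenyl)prop-2-en-1-yl methyl carbonate | COC(=O)OC/C=C/c1ccc(OC)c(OC)c1 | intermediate
6 | tert-butyl 3-oxobutanoate | CC(=O)CC(=O)OC(C)(C)C | starting material
7 | tert-butyl 2-[(1R)-1-(3,4-dimethoxyphenyl)prop-2-en-1-yl]-3-oxobutanoate (C2 epimers) | CC(=O)C(C(=O)OC(C)(C)C)[C@@H](C=C)c1ccc(OC)c(OC)c1 | intermediate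
8 | tert-butyl 7-(acetyloxy)-2-[(1R)-1-(3,4-dimethoxyphenyl)prop-2-en-1-yl]-3-oxo-6-(prop-2-en-1-yl)hept-6-enoate (C2 epimers, E/Z) | CC(=O)OC=C(CC=C)CCC(=O)C(C(=O)OC(C)(C)C)[C@@H](C=C)c1ccc(OC)c(OC)c1 | intermediate
9 | tert-butyl 7-(acetyloxy)-2-bromo-2-[(1S)-1-(3,4-dimethoxyphenyl)prop-2-en-1-yl]-3-oxo-6-(prop-2-en-1-yl)hept-6-enoate (C2 epimers, E/Z) | CC(=O)OC=C(CC=C)CCC(=O)C(Br)(C(=O)OC(C)(C)C)[C@@H](C=C)c1ccc(OC)c(OC)c1 | intermediate
10 | 7-(acetyloxy)-2-bromo-2-[(1S)-1-(3,4-dimethoxyphenyl)prop-2-en-1-yl]-3-oxo-6-(prop-2-en-1-yl)hept-6-enoic acid | CC(=O)OC=C(CC=C)CCC(=O)C(Br)(C(=O)O)[C@@H](C=C)c1ccc(OC)c(OC)c1 | intermediate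
11 | (7S)-6-bromo-7-(3,4-dimethoxyphenyl)-5-oxo-2-(prop-2-en-1-yl)nona-1,8-dien-1-yl acetate (C6 epimers, E/Z) | CC(=O)OC=C(CC=C)CCC(=O)C(Br)[C@@H](C=C)c1ccc(OC)c(OC)c1 | intermediate
12 | (1S,5S,6R,7R)-6-(3,4-dimethoxyphenyl)-7-methyl-4-oxo-1-(prop-2-en-1-yl)bicyclo[3.2.1]octan-8-yl acetate (C8 epimers) | C=CC[C@]12CCC(=O)[C@H](C1OC(C)=O)[C@H](c1ccc(OC)c(OC)c1)[C@H]2C | intermediate
13 | (1R,5S,6R,7R)-6-(3,4-dimethoxyphenyl)-7-methyl-1-(prop-2-en-1-yl)-4-[(trimethylsilyl)oxy]bicyclo[3.2.1]oct-3-en-8-yl acetate | C=CC[C@]12CC=C(O[Si](C)(C)C)[C@H](C1OC(C)=O)[C@H](c1ccc(OC)c(OC)c1)[C@H]2C | intermediate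
14 | (1R,5S,6R,7R)-6-(3,4-dimethoxyphenyl)-3-hydroxy-7-methyl-4-oxo-1-(prop-2-en-1-yl)bicyclo[3.2.1]octan-8-yl acetate (C3 and C8 epimers) | C=CC[C@]12CC(O)C(=O)[C@H](C1OC(C)=O)[C@H](c1ccc(OC)c(OC)c1)[C@H]2C | intermediate
15 | (1S,5R,6R,7R)-7-(3,4-dimethoxyphenyl)-3,8-dihydroxy-6-methyl-5-(prop-2-en-1-yl)bicyclo[3.2.1]octan-2-one (C3 and C8 epimers) | C=CC[C@]12CC(O)C(=O)[C@H](C1O)[C@H](c1ccc(OC)c(OC)c1)[C@H]2C | intermediate
16 | (1S,5S,6R,7R)-7-(3,4-dimethoxyphenyl)-3-hydroxy-6-methyl-5-(prop-2-en-1-yl)bicyclo[3.2.1]oct-3-ene-2,8-dione | C=CC[C@]12C=C(O)C(=O)[C@H](C1=O)[C@H](c1ccc(OC)c(OC)c1)[C@H]2C | intermediate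
17 | (1S,5S,6R,7R)-7-(3,4-dimethoxyphenyl)-3-methoxy-6-methyl-5-(prop-2-en-1-yl)bicyclo[3.2.1]oct-3-ene-2,8-dione (kadsurenin D) | C=CC[C@]12C=C(OC)C(=O)[C@H](C1=O)[C@H](c1ccc(OC)c(OC)c1)[C@H]2C | target

**Step count**

Total: 12 steps. Longest linear sequence: 10 steps (4 to 17 through steps 3 to 12; equally 1 to 17 through steps 1, 2 and 5 to 12).

**Steps most likely to fail**

Step 8. The alpha-keto radical may add to the substituted alkene carbon (5-exo) instead of the acetoxy-bearing end. It may also undergo a 1,2-vinyl shift (3-exo closure, then ring opening to the benzylic radical), or be reduced before it cyclises. Facial selectivity at the radical carbon may be poor and give the endo-aryl series. Fallback, from 8 back to 12: the beta-keto ester 8 is oxidised with Mn(OAc)3 in ethanol, so that the doubly stabilised, more electrophilic radical carrying the ester group undergoes the same two closures and the last radical takes hydrogen from the solvent. This should give tert-butyl 8-(acetyloxy)-7-(3,4-dimethoxyphenyl)-6-methyl-2-oxo-5-(prop-2-en-1-yl)bicyclo[3.2.1]octane-1-carboxylate F1. TFA then frees the bridgehead acid F2, which is converted with 2-mercaptopyridine N-oxide and DCC into the thiohydroxamate ester F3. Barton decarboxylation (light, t-BuSH) replaces the carboxyl group by hydrogen with retention at the bridgehead and returns 12.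

Step 5. Acyl transfer from the enol acetate to the strongly basic dianion may compete with displacement of the bromide. Fallback, from 3 and 5 back to 8: the soft sodium enolate of di-tert-butyl malonate is alkylated with 3 to give di-tert-butyl 2-[3-(acetyloxy)-2-(prop-2-en-1-yl)prop-2-en-1-yl]propanedioate F4. TFA followed by heating in toluene gives 5-(acetyloxy)-4-(prop-2-en-1-yl)pent-4-enoic acid F5. Its acid chloride acylates Meldrum's acid (pyridine) to give 5-[5-(acetyloxy)-1-hydroxy-4-(prop-2-en-1-yl)pent-4-en-1-ylidene]-2,2-dimethyl-1,3-dioxane-4,6-dione F6. Heating with t-BuOH gives tert-butyl 7-(acetyloxy)-3-oxo-6-(prop-2-en-1-yl)hept-6-enoate F7. The iridium-catalysed allylation of step 4 is then run on F7 with carbonate 5 under base-free conditions and gives 8.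

Step 10. The alkoxide at the bridge carbon is beta to the ring ketone and may open by retro-aldol cleavage, with loss of the bridgehead configuration on reclosure. Fallback, from 14 back to 16: 14 is treated with excess DIBAL-H at −78 °C, which reduces the ketone and cleaves the acetate without a free beta-keto alkoxide. This should give 7-(3,4-dimethoxyphenyl)-6-methyl-5-(prop-2-en-1-yl)bicyclo[3.2.1]octane-2,3,8-triol F8. Oxidation of all three carbinols with IBX in DMSO gives 16 directly.

Further compounds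
F1 | step 8 | tert-butyl 8-(acetyloxy)-7-(3,4-dimethoxyphenyl)-6-methyl-2-oxo-5-(prop-2-en-1-yl)bicyclo[3.2.1]octane-1-carboxylate (ring configuration as in 12) | C=CC[C@]12CCC(=O)[C@](C(=O)OC(C)(C)C)(C1OC(C)=O)[C@H](c1ccc(OC)c(OC)c1)[C@H]2C
F2 | step 8 | 8-(acetyloxy)-7-(3,4-dimethoxyphenyl)-6-methyl-2-oxo-5-(prop-2-en-1-yl)bicyclo[3.2.1]octane-1-carboxylic acid | C=CC[C@]12CCC(=O)[C@](C(=O)O)(C1OC(C)=O)[C@H](c1ccc(OC)c(OC)c1)[C@H]2C
F3 | step 8 | 2-thioxopyridin-1(2H)-yl 8-(acetyloxy)-7-(3,4-dimethoxyphenyl)-6-methyl-2-oxo-5-(prop-2-en-1-yl)bicyclo[3.2.1]octane-1-carboxylate | C=CC[C@]12CCC(=O)[C@](C(=O)ON3C=CC=CC3=S)(C1OC(C)=O)[C@H](c1ccc(OC)c(OC)c1)[C@H]2C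
F4 | step 5 | di-tert-butyl 2-[3-(acetyloxy)-2-(prop-2-en-1-yl)prop-2-en-1-yl]propanedioate | CC(=O)OC=C(CC=C)CC(C(=O)OC(C)(C)C)C(=O)OC(C)(C)C
F5 | step 5 | 5-(acetyloxy)-4-(prop-2-en-1-yl)pent-4-enoic acid | CC(=O)OC=C(CC=C)CCC(=O)O
F6 | step 5 | 5-[5-(acetyloxy)-1-hydroxy-4-(prop-2-en-1-yl)pent-4-en-1-ylidene]-2,2-dimethyl-1,3-dioxane-4,6-dione | CC(=O)OC=C(CC=C)CCC(O)=C1C(=O)OC(C)(C)OC1=O
F7 | step 5 | tert-butyl 7-(acetyloxy)-3-oxo-6-(prop-2-en-1-yl)hept-6-enoate | CC(=O)OC=C(CC=C)CCC(=O)CC(=O)OC(C)(C)C
F8 | step 10 | 7-(3,4-dimethoxyphenyl)-6-methyl-5-(prop-2-en-1-yl)bicyclo[3.2.1]octane-2,3,8-triol (ring configuration as in 15) | C=CC[C@]12CC(O)C(O)[C@H](C1O)[C@H](c1ccc(OC)c(OC)c1)[C@H]2C
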